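Ring locants: C1 (allylic CHOAc), C2=C3(Me), C4, C5, C6=C7 (bearing carboxyl C14), C8, C9 (CHOAc), C10 (CH-iPr). Everything rests on cutting C4–C5, the central bond of the 1,5-diene in the ten-membered ring. C4 is a primary allylic carbon and C5 is the vinylogous alpha position of C14. The key step, an intramolecular SN2 alkylation, closes the carbocycle in one operation and carries both ring-cis alkenes and the C1/C10/C9 triad through untouched. Its precursor is an open chain with an allylic chloride at C4 and a traceless phenylsulfonyl group at C5. The triad comes from an Evans syn aldol and an Evans–Tishchenko reduction.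

Key step: step 13

Remark: the C5 centre created in step 13 is taken as a mixture of epimers (left undefined in the SMILES of 23), because step 14 removes it.

Step 1
Reactants: 1 prop-2-yn-1-ol
Product: 3 (Z)-3-iodo-2-methylprop-2-en-1-ol, via vinylmagnesium alkoxide 2 (not isolated)
Conditions: MeMgBr (2.3 equiv), CuI (10 mol %), Et2O, −10 °C to rt; then I2, −10 °C; aq NH4Cl
Reagents that add atoms: methylmagnesium bromide C[Mg]Br; iodine II
Why: Copper-catalysed anti-carbomagnesiation of the propargylic alkoxide puts methyl on the internal carbon and magnesium on the terminal carbon cis to CH2O (chelate), and iodinolysis with retention gives the Z-vinyl iodide that later fixes the ring-cis C2=C3 geometry.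

Step 2
Reactants: 3 (Z)-3-iodo-2-methylprop-2-en-1-ol
Product: 4 1-({[(2Z)-3-iodo-2-methylprop-2-en-1-yl]oxy}methyl)-4-methoxybenzene
Conditions: NaH, 4-methoxybenzyl chloride, Bu4NI (cat.), THF, 0 °C to rt
Reagents that add atoms: 4-methoxybenzyl chloride COc1ccc(CCl)cc1
Why: Williamson ether synthesis gives an ether that survives the organolithium, samarium, palladium and ruthenium steps and is removed oxidatively in step 11.

Step 3
Reactants: 5 3-bromobut-3-en-1-ol
Product: 6 3-bromobut-3-enal
Conditions: Dess–Martin periodinane, CH2Cl2, 0 °C; used at once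
Reagents that add atoms: none
Why: Dess–Martin oxidation is neutral and fast, so the β,γ-unsaturated aldehyde should form without migration of the double bond into conjugation.

Step 4
Reactants: 7 (S)-4-benzyl-3-(3-methylbutanoyl)-1,3-oxazolidin-2-one; 6 3-bromobut-3-enal
Product: 10 (S)-4-benzyl-3-[(2S,3R)-5-bromo-3-hydroxy-2-(propan-2-yl)hex-5-enoyl]-1,3-oxazolidin-2-one, via boron enolate 8 (not isolated), via boron aldolate 9 (not isolated)
Conditions: Bu2BOTf, Et3N, CH2Cl2, −78 to 0 °C; 6, −78 to 0 °C; then H2O2, MeOH, pH 7 buffer, 0 °C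
Reagents that add atoms: none
Why: Evans syn aldol reaction, in which the (Z)-boron enolate reacts through a Zimmerman–Traxler chair on the face away from the benzyl group of the auxiliary and so sets C10 and C9 (2S,3R, 9,10-syn) together.

Step 5
Reactants: 10 aldol adduct
Product: 11 (2S,3R)-5-bromo-3-hydroxy-N-methoxy-N-methyl-2-(propan-2-yl)hex-5-enamide
Conditions: MeNH(OMe)·HCl, AlMe3, CH2Cl2, −10 °C to rt; Rochelle salt work-up
Reagents that add atoms: N,O-dimethylhydroxylamine hydrochloride CNOC.Cl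
Why: Aluminium-amide transamidation of the imide (Weinreb amide synthesis), assisted by the free β-hydroxyl, releases the auxiliary without touching C10.

Step 6
Reactants: 4 vinyl iodide; 11 Weinreb amide
Product: 14 (2Z,5S,6R)-8-bromo-6-hydroxy-1-[(4-methoxybenzyl)oxy]-2-methyl-5-(propan-2-yl)nona-2,8-dien-4-one, via vinyllithium 12 (not isolated), via magnesium alkoxide 13 (not isolated)
Conditions: 4, t-BuLi (2 equiv), Et2O, −78 °C; separately 11, i-PrMgCl (1 equiv), THF, −78 °C; combine, −78 to −20 °C; aq NH4Cl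
Reagents that add atoms: none
Why: Iodine–lithium exchange with retention of geometry, then Weinreb ketone synthesis, stops at the ketone because the chelated tetrahedral adduct lasts until work-up, and the prior magnesium alkoxide saves one equivalent of 12.

Step 7
Reactants: 14 β-hydroxy Z-enone
Product: 15 (2Z,4R,5R,6R)-8-bromo-4-hydroxy-1-[(4-methoxybenzyl)oxy]-2-methyl-5-(propan-2-yl)nona-2,8-dien-6-yl acetate
Conditions: SmI2 (0.3 equiv), CH3CHO (6 equiv), THF, −10 °C
Reagents that add atoms: acetaldehyde CC=O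
Why: Evans–Tishchenko reduction, in which the C9 hemiacetal of acetaldehyde bound to trivalent samarium delivers hydride to the C1 ketone through a chair-like bicyclic transition state, sets C1 1,3-anti to C9 and leaves the C9 oxygen as its acetate.

Step 8
Reactants: 15 hydroxy acetate
Product: 16 (2Z,4R,5S,6R)-8-bromo-4-[(tert-butyldimethylsilyl)oxy]-1-[(4-methoxybenzyl)oxy]-2-methyl-5-(propan-2-yl)nona-2,8-dien-6-yl acetate
Conditions: TBSOTf, 2,6-lutidine, CH2Cl2, −78 to 0 °C
Reagents that add atoms: tert-butyldimethylsilyl triflate CC(C)(C)[Si](C)(C)OS(=O)(=O)C(F)(F)F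
Why: Silylation with the silyl triflate masks the hindered allylic C1 hydroxyl so that it can neither cyclise onto C4 in step 13 nor ionise under palladium in step 14.

Step 9
Reactants: 16 vinyl bromide
Product: 17 2-(trimethylsilyl)ethyl (4R,5S,6R,7Z)-4-acetoxy-6-[(tert-butyldimethylsilyl)oxy]-9-[(4-methoxybenzyl)oxy]-8-methyl-2-methylidene-5-(propan-2-yl)non-7-enoate
Conditions: Pd(PPh3)4 (5 mol %), CO (1 atm), 2-(trimethylsilyl)ethanol (5 equiv), Et3N, DMF, 70 °C
Reagents that add atoms: carbon monoxide [C-]#[O+]; 2-(trimethylsilyl)ethanol C[Si](C)(C)CCO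
Why: Palladium-catalysed alkoxycarbonylation of the 2-bromoalkene (oxidative addition to zerovalent palladium, CO insertion, alcoholysis) installs C14 directly as a fluoride-labile ester.

Step 10
Reactants: 17 acrylate; 18 allyl phenyl sulfone
Product: 19 2-(trimethylsilyl)ethyl (2E,4R,5S,6R,7Z)-4-acetoxy-6-[(tert-butyldimethylsilyl)oxy]-9-[(4-methoxybenzyl)oxy]-8-methyl-2-[2-(phenylsulfonyl)ethylidene]-5-(propan-2-yl)non-7-enoate
Conditions: second-generation Hoveyda–Grubbs catalyst (10 mol %), 18 (4 equiv), 1,4-benzoquinone (20 mol %), CH2Cl2, 40 °C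
Reagents that add atoms: none
Why: Olefin cross-metathesis of the 1,1-disubstituted acrylate with excess terminal olefin should give the trisubstituted enoate under thermodynamic control with the new CH2 trans to the ester, that is C5 cis to C8 as the ring requires.

Step 11
Reactants: 19 sulfone ester
Product: 20 2-(trimethylsilyl)ethyl (2E,4R,5S,6R,7Z)-4-acetoxy-6-[(tert-butyldimethylsilyl)oxy]-9-hydroxy-8-methyl-2-[2-(phenylsulfonyl)ethylidene]-5-(propan-2-yl)non-7-enoate
Conditions: DDQ, CH2Cl2/pH 7 buffer, 0 °C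
Reagents that add atoms: none
Why: Oxidative cleavage of the 4-methoxybenzyl ether (hydride abstraction by DDQ, then hydrolysis) leaves the silyl ether, esters, sulfone and both alkenes intact.

Step 12
Reactants: 20 allylic alcohol
Product: 21 2-(trimethylsilyl)ethyl (2E,4R,5S,6R,7Z)-4-acetoxy-6-[(tert-butyldimethylsilyl)oxy]-9-chloro-8-methyl-2-[2-(phenylsulfonyl)ethylidene]-5-(propan-2-yl)non-7-enoate
Conditions: PPh3, N-chlorosuccinimide, CH2Cl2, −20 to 0 °C
Reagents that add atoms: N-chlorosuccinimide O=C1CCC(=O)N1Cl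
Why: Appel-type chlorination through the alkoxyphosphonium salt is neutral and proceeds by SN2 at the primary carbon, so the allylic chloride should form without transposition or loss of the Z geometry.

Step 13
Reactants: 21 allylic chloride
Product: 23 2-(trimethylsilyl)ethyl (1E,5Z,7R,8S,9R)-9-acetoxy-7-[(tert-butyldimethylsilyl)oxy]-5-methyl-3-(phenylsulfonyl)-8-(propan-2-yl)cyclodeca-1,5-diene-1-carboxylate (both epimers at the sulfone carbon), via caesium carbanion 22 (not isolated)
Conditions: Cs2CO3 (2 equiv), Bu4NI (20 mol %), MeCN, 50 °C, syringe-pump addition of 21 to 0.002 M; AcOH quench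
Reagents that add atoms: none
Why: Cs2CO3 removes the C5 proton, which is acidified by the sulfone and, through C6=C7, by the C14 ester, and the soft carbanion 22 displaces the primary allylic chloride at C4 by SN2 (iodide catalysis), forming C4–C5. The closest known reaction type is the intramolecular alkylation of sulfone-stabilised allylic carbanions by allylic halides that closes medium-ring terpenoid carbocycles. One ring closes, the ten-membered carbocycle, in a 10-exo-tet mode under high dilution. The only new stereocentre, C5, is not controlled and is erased in step 14, while C1, C9 and C10 are spectators. The step needs C5 over C7 attack, SN2 over SN2' and ring closure over oligomerisation: C7 is already fully substituted and would give an eight-membered ring with a quaternary carbon, C4 is primary whereas C2 is shielded by the C1 silyl ether, and the two ring-cis alkenes fold the chain so that C4 and C5 meet. No metal allyl species is involved, so both alkene geometries pass unchanged into the ring.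

Step 14
Reactants: 23 macrocyclic sulfone
Product: 24 2-(trimethylsilyl)ethyl (1E,5Z,7R,8S,9R)-9-acetoxy-7-[(tert-butyldimethylsilyl)oxy]-5-methyl-8-(propan-2-yl)cyclodeca-1,5-diene-1-carboxylate
Conditions: Pd(PPh3)4 (10 mol %), NaBH4, THF/i-PrOH, 0 °C
Reagents that add atoms: none
Why: Palladium-catalysed hydrogenolysis of the allylic sulfone, in which zerovalent palladium ionises the C5–S bond and hydride attacks the allyl complex at the less hindered C5 terminus remote from the ester, should restore the conjugated enoate in its more stable ring-cis form.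

Step 15
Reactants: 24 macrocyclic ester
Product: 25 (1E,5Z,7R,8R,9R)-9-acetoxy-7-hydroxy-5-methyl-8-(propan-2-yl)cyclodeca-1,5-diene-1-carboxylic acid
Conditions: Bu4NF (4 equiv), AcOH (4 equiv), THF, rt to 40 °C
Reagents that add atoms: none
Why: Fluoride cleaves the C1 silyl ether and triggers the β-elimination of the 2-(trimethylsilyl)ethyl ester in the same operation, while the acetic acid buffer keeps the C9 acetate in place.

Step 16
Reactants: 25 hydroxy acid
Product: 26 (1E,5Z,7R,8S,9R)-7,9-diacetoxy-5-methyl-8-(propan-2-yl)cyclodeca-1,5-diene-1-carboxylic acid (target)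
Conditions: Ac2O, pyridine, DMAP (cat.), CH2Cl2, 0 °C to rt; then aq NaHCO3/THF, then pH 3
Reagents that add atoms: acetic anhydride CC(=O)OC(C)=O
Why: DMAP-catalysed acetylation esterifies the C1 hydroxyl, and the mixed anhydride formed at C14 is hydrolysed in the bicarbonate work-up, which returns the free acid.

Compound list
1 | prop-2-yn-1-ol | C#CCO | starting material
2 | bromomagnesium (Z)-3-(bromomagnesio)-2-methylprop-2-en-1-olate | Br[Mg]/C=C(/C)CO[Mg]Br | intermediate
3 | (Z)-3-iodo-2-methylprop-2-en-1-ol | I/C=C(/C)CO | intermediate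
4 | 1-({[(2Z)-3-iodo-2-methylprop-2-en-1-yl]oxy}methyl)-4-methoxybenzene | I/C=C(/C)COCc1ccc(OC)cc1 | intermediate
5 | 3-bromobut-3-en-1-ol | C=C(Br)CCO | starting material
6 | 3-bromobut-3-enal | C=C(Br)CC=O | intermediate
7 | (S)-4-benzyl-3-(3-methylbutanoyl)-1,3-oxazolidin-2-one | CC(C)CC(=O)N1[C@@H](Cc2ccccc2)COC1=O | starting material
8 | dibutylboron (Z)-enolate of 7 | CC(C)/C=C(\OB(CCCC)CCCC)N1[C@@H](Cc2ccccc2)COC1=O | intermediate
9 | dibutylboron aldolate of 10 | O=C(N1[C@@H](Cc2ccccc2)COC1=O)[C@H]([C@@H](CC(Br)=C)OB(CCCC)CCCC)C(C)C | intermediate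
10 | (S)-4-benzyl-3-[(2S,3R)-5-bromo-3-hydroxy-2-(propan-2-yl)hex-5-enoyl]-1,3-oxazolidin-2-one | O=C(N1[C@@H](Cc2ccccc2)COC1=O)[C@H]([C@@H](CC(Br)=C)O)C(C)C | intermediate
11 | (2S,3R)-5-bromo-3-hydroxy-N-methoxy-N-methyl-2-(propan-2-yl)hex-5-enamide | CON(C)C(=O)[C@H]([C@@H](CC(Br)=C)O)C(C)C | intermediate
12 | (Z)-3-[(4-methoxybenzyl)oxy]-2-methylprop-1-en-1-yllithium | [Li]/C=C(/C)COCc1ccc(OC)cc1 | intermediate
13 | chloromagnesium alkoxide of 11 | CON(C)C(=O)[C@H]([C@@H](CC(Br)=C)O[Mg]Cl)C(C)C | intermediate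
14 | (2Z,5S,6R)-8-bromo-6-hydroxy-1-[(4-methoxybenzyl)oxy]-2-methyl-5-(propan-2-yl)nona-2,8-dien-4-one | O=C(/C=C(/C)COCc1ccc(OC)cc1)[C@H]([C@@H](CC(Br)=C)O)C(C)C | intermediate
15 | (2Z,4R,5R,6R)-8-bromo-4-hydroxy-1-[(4-methoxybenzyl)oxy]-2-methyl-5-(propan-2-yl)nona-2,8-dien-6-yl acetate | O[C@H](/C=C(/C)COCc1ccc(OC)cc1)[C@H]([C@@H](CC(Br)=C)OC(C)=O)C(C)C | intermediate
16 | (2Z,4R,5S,6R)-8-bromo-4-[(tert-butyldimethylsilyl)oxy]-1-[(4-methoxybenzyl)oxy]-2-methyl-5-(propan-2-yl)nona-2,8-dien-6-yl acetate | CC(C)(C)[Si](C)(C)O[C@H](/C=C(/C)COCc1ccc(OC)cc1)[C@H]([C@@H](CC(Br)=C)OC(C)=O)C(C)C | intermediate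
17 | 2-(trimethylsilyl)ethyl (4R,5S,6R,7Z)-4-acetoxy-6-[(tert-butyldimethylsilyl)oxy]-9-[(4-methoxybenzyl)oxy]-8-methyl-2-methylidene-5-(propan-2-yl)non-7-enoate | CC(C)(C)[Si](C)(C)O[C@H](/C=C(/C)COCc1ccc(OC)cc1)[C@H]([C@@H](CC(=C)C(=O)OCC[Si](C)(C)C)OC(C)=O)C(C)C | intermediate
18 | allyl phenyl sulfone | C=CCS(=O)(=O)c1ccccc1 | starting material
19 | 2-(trimethylsilyl)ethyl (2E,4R,5S,6R,7Z)-4-acetoxy-6-[(tert-butyldimethylsilyl)oxy]-9-[(4-methoxybenzyl)oxy]-8-methyl-2-[2-(phenylsulfonyl)ethylidene]-5-(propan-2-yl)non-7-enoate | CC(C)(C)[Si](C)(C)O[C@H](/C=C(/C)COCc1ccc(OC)cc1)[C@H]([C@@H](C/C(=C\CS(=O)(=O)c1ccccc1)C(=O)OCC[Si](C)(C)C)OC(C)=O)C(C)C | intermediate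
20 | 9-hydroxy analogue of 19 (free C4 allylic alcohol) | CC(C)(C)[Si](C)(C)O[C@H](/C=C(/C)CO)[C@H]([C@@H](C/C(=C\CS(=O)(=O)c1ccccc1)C(=O)OCC[Si](C)(C)C)OC(C)=O)C(C)C | intermediate
21 | 9-chloro analogue of 19 (C4 allylic chloride) | CC(C)(C)[Si](C)(C)O[C@H](/C=C(/C)CCl)[C@H]([C@@H](C/C(=C\CS(=O)(=O)c1ccccc1)C(=O)OCC[Si](C)(C)C)OC(C)=O)C(C)C | intermediate
22 | caesium salt of the C5 carbanion of 21 | [Cs+].CC(C)(C)[Si](C)(C)O[C@H](/C=C(/C)CCl)[C@H]([C@@H](C/C(=C\[CH-]S(=O)(=O)c1ccccc1)C(=O)OCC[Si](C)(C)C)OC(C)=O)C(C)C | intermediate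
23 | 2-(trimethylsilyl)ethyl (1E,5Z,7R,8S,9R)-9-acetoxy-7-[(tert-butyldimethylsilyl)oxy]-5-methyl-3-(phenylsulfonyl)-8-(propan-2-yl)cyclodeca-1,5-diene-1-carboxylate | CC(C)(C)[Si](C)(C)O[C@@H]1/C=C(/C)CC(S(=O)(=O)c2ccccc2)/C=C(/C(=O)OCC[Si](C)(C)C)C[C@@H](OC(C)=O)[C@@H]1C(C)C | intermediate
24 | 2-(trimethylsilyl)ethyl (1E,5Z,7R,8S,9R)-9-acetoxy-7-[(tert-butyldimethylsilyl)oxy]-5-methyl-8-(propan-2-yl)cyclodeca-1,5-diene-1-carboxylate | CC(C)(C)[Si](C)(C)O[C@@H]1/C=C(/C)CC/C=C(/C(=O)OCC[Si](C)(C)C)C[C@@H](OC(C)=O)[C@@H]1C(C)C | intermediate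
25 | (1E,5Z,7R,8R,9R)-9-acetoxy-7-hydroxy-5-methyl-8-(propan-2-yl)cyclodeca-1,5-diene-1-carboxylic acid | O[C@@H]1/C=C(/C)CC/C=C(/C(=O)O)C[C@@H](OC(C)=O)[C@@H]1C(C)C | intermediate
26 | (1E,5Z,7R,8S,9R)-7,9-diacetoxy-5-methyl-8-(propan-2-yl)cyclodeca-1,5-diene-1-carboxylic acid | CC(=O)O[C@@H]1/C=C(/C)CC/C=C(/C(=O)O)C[C@@H](OC(C)=O)[C@@H]1C(C)C | target

Total step count: 16. Longest linear sequence: 14 (steps 3 to 16; the vinyl iodide branch, steps 1 and 2, joins at step 6).

Steps most likely to fail

Step 13. The closure may lose to oligomerisation, to attack through C7, or to a base-induced drift of the C6=C7 bond towards the sulfone after ring closure. The fallback sets out from alcohol 20. It closes the same bond without halide or carbonate base, by a Mitsunobu-type dehydrative C-alkylation with cyanomethylenetributylphosphorane (toluene, 90 °C, slow addition). The phosphorane takes the C5 proton and activates the C4 hydroxyl as its phosphonium salt for SN2 displacement. The route is rejoined at 23, and no new compound is made (F0).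

Step 10. The hindered 1,1-disubstituted acrylate may react too slowly, so that homodimerisation of the partner and ruthenium-hydride isomerisation of the acidic sulfone product take over. The fallback sets out from 17 and separates the alkene formation from the sulfone. Cross-metathesis with a large excess of small, non-acidic allyl chloride gives 2-(trimethylsilyl)ethyl (2E,4R,5S,6R,7Z)-4-acetoxy-6-[(tert-butyldimethylsilyl)oxy]-2-(2-chloroethylidene)-9-[(4-methoxybenzyl)oxy]-8-methyl-5-(propan-2-yl)non-7-enoate F1. SN2 displacement with sodium benzenesulfinate in DMF then brings in the sulfone, and the route is rejoined at 19.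

Step 14. Hydride may be delivered to C7, or the allyl complex may lose a β-hydrogen from C8. The fallback sets out from 23 and removes the sulfone by electron transfer instead. SmI2 in THF/MeOH at −78 °C expels sulfinate, and kinetic α-protonation of the dienolate gives the deconjugated ester 2-(trimethylsilyl)ethyl (5Z,7R,8S,9R)-9-acetoxy-7-[(tert-butyldimethylsilyl)oxy]-5-methyl-8-(propan-2-yl)cyclodeca-2,5-diene-1-carboxylate F2. DBU in CH2Cl2 then moves the double bond back into conjugation under thermodynamic control, and the route is rejoined at 24.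

Further compounds
F0 | step 13 | none | none
F1 | step 10 | 2-(trimethylsilyl)ethyl (2E,4R,5S,6R,7Z)-4-acetoxy-6-[(tert-butyldimethylsilyl)oxy]-2-(2-chloroethylidene)-9-[(4-methoxybenzyl)oxy]-8-methyl-5-(propan-2-yl)non-7-enoate | CC(C)(C)[Si](C)(C)O[C@H](/C=C(/C)COCc1ccc(OC)cc1)[C@H]([C@@H](C/C(=C\CCl)C(=O)OCC[Si](C)(C)C)OC(C)=O)C(C)C
F2 | step 14 | 2-(trimethylsilyl)ethyl (5Z,7R,8S,9R)-9-acetoxy-7-[(tert-butyldimethylsilyl)oxy]-5-methyl-8-(propan-2-yl)cyclodeca-2,5-diene-1-carboxylate | CC(C)(C)[Si](C)(C)O[C@@H]1/C=C(/C)CC=CC(C(=O)OCC[Si](C)(C)C)C[C@@H](OC(C)=O)[C@@H]1C(C)C
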